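**Retrosynthetic overview**

1. Last disconnection: open the furan ring (C3–C1′ and C2–O bonds). This gives a 2-(methylthio)pyranochromone (nucleophilic C3, leaving group on C2) and 2,2-dimethylchromene-5,8-dione, the latter made in the same flask by oxidative dearomatisation of 2,2-dimethyl-2H-chromen-8-ol.
2. The 2-(methylthio)chromone comes from CS2/MeI on a mono-MOM chroman acetophenone, itself from a one-step isoprene annulation that desymmetrises phloroacetophenone.
3. The chromenol comes from catechol by a propargyl-ether Claisen cascade.
4. Ring order: A-ring dihydropyran, then γ-pyranone (left branch); B-ring 2H-pyran (right branch); furan last, in the fragment union.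

Assumption: the target has no stereogenic element (both quaternary carbons carry two methyls; the only non-aromatic C=C is endocyclic), so there is no stereochemistry to set.

**Route**

Step 1
Reactants: 1, 2,4,6-trihydroxyacetophenone (phloroacetophenone, used in 1.5-fold excess); 2, isoprene
Product: 3, 1-(5,7-dihydroxy-2,2-dimethylchroman-6-yl)ethan-1-one
Conditions: Amberlyst-15, THF–heptane, 65 °C, slow addition of isoprene
Reagents that add atoms: isoprene (reactant 2), C=CC(C)=C
Why: Acid-catalysed Friedel–Crafts prenylation then hydroalkoxylation; the two ring CH positions of symmetric 1 are equivalent, and the tertiary cation is captured by the non-chelated para-OH because the flanking ortho-OH is held in the C=O···HO chelate, so the 6-acetyl chroman is the major product (minor 8-acetyl isomer and bis-chroman removed by chromatography).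

Step 2
Reactants: 3
Product: 4, 1-[5-hydroxy-7-(methoxymethoxy)-2,2-dimethylchroman-6-yl]ethan-1-one
Conditions: MOMCl (1.05 equiv), i-Pr2NEt, CH2Cl2, 0 °C
Reagents that add atoms: chloromethyl methyl ether, COCCl
Why: Selective phenol O-alkylation; the 5-OH, buttressed by the C4 methylene, sits in the chelate with the acetyl group, so the unhindered 7-OH reacts, masking the oxygen that must become the free 5-OH of the chromone and leaving only the correct phenol to close the pyranone.

Step 3
Reactants: 4
Product: 5, 5-(methoxymethoxy)-8,8-dimethyl-2-(methylsulfanyl)-9,10-dihydro-4H,8H-pyrano[2,3-f]chromen-4-one (angular pyranochromone, SMe on C2, H on C3)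
Conditions: t-BuOK (3.2 equiv), CS2 (1.2 equiv), THF, 0 °C to rt; MeI (2.05 equiv), rt; then 60 °C
Reagents that add atoms: carbon disulfide, S=C=S; iodomethane, CI
Why: α-Oxo ketene dithioacetal formation (enolate + CS2, double S-methylation) followed by intramolecular addition–elimination of the only free phenoxide with loss of MeS⁻, the standard 2-(methylthio)chromone synthesis; regiochemistry is fixed because one ortho oxygen is MOM-protected.

Step 4
Reactants: 6, catechol (3 equiv); 7, 3-chloro-3-methylbut-1-yne
Product: 8, 2-[(2-methylbut-3-yn-2-yl)oxy]phenol
Conditions: K2CO3, KI, CuI (cat.), acetone, 55 °C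
Reagents that add atoms: 3-chloro-3-methylbut-1-yne (reactant 7), CC(C)(Cl)C#C
Why: Copper-assisted O-propargylation of a phenol with a tertiary propargyl chloride; excess symmetric catechol ensures mono-etherification.

Step 5
Reactants: 8
Product: 9, 2,2-dimethyl-2H-chromen-8-ol
Conditions: PhNEt2, 180 °C
Reagents that add atoms: none
Why: Aryl propargyl ether Claisen rearrangement, 1,5-H shift and oxa-6π electrocyclisation; only one ortho carbon is free, so a single chromene forms.

Step 6 (key step)
Reactants: 9 (2.0 equiv); 5 (1.0 equiv)
Product: 12, Formosanatin D, via 10 (2,2-dimethyl-2H-chromene-5,8-dione) and 11 (5-O-MOM Formosanatin D), neither isolated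
Conditions: (i) 9, PhI(OAc)2 (3.9 equiv, i.e. just under 2 per phenol), HFIP–H2O 9:1, 0 °C, 20 min; (ii) add 5, Sc(OTf)3 (10 mol %), 40 °C, N2 sparge; (iii) MeOH, 3 M HCl, 45 °C
Reagents that add atoms: water, O (its oxygen becomes C5=O of the quinone and then the furan oxygen)
Why: Proposed new method: PhI(OAc)2/H2O dearomatises the para-unsubstituted phenol 9 to p-quinone 10 (water adds para to the phenoxonium ion, then a second oxidation); C3 of 5, the α-carbon of a cyclic α-oxo ketene O,S-acetal, adds to C6 of 10 (β to the ketone-like C8=O, which is activated by Sc(III)/HFIP through chelation with O1, whereas C5=O is a deactivated vinylogous ester), the new hydroquinone C5-OH attacks C2 and MeSH is expelled to aromatise the furan, and acid then removes the MOM group; the closest known reactions are the Nenitzescu benzofuran synthesis, the Lewis-acid formal [3+2] annulation of α-oxo ketene dithioacetals with p-quinones, and hypervalent-iodine phenol-to-quinone oxidation.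

Notes on Step 6: PhI(OAc)2 is kept limiting so no iodine(III) remains when the thioether 5 is added. The quinone is used in excess because the MeSH released can add to it; the N2 sparge removes MeSH.

**Compound list**

1 | 2,4,6-trihydroxyacetophenone | CC(=O)c1c(O)cc(O)cc1O | starting material
2 | isoprene | C=CC(C)=C | starting material
3 | 1-(5,7-dihydroxy-2,2-dimethylchroman-6-yl)ethan-1-one | CC(=O)c1c(O)cc2OC(C)(C)CCc2c1O | intermediate
4 | 1-[5-hydroxy-7-(methoxymethoxy)-2,2-dimethylchroman-6-yl]ethan-1-one | CC(=O)c1c(OCOC)cc2OC(C)(C)CCc2c1O | intermediate
5 | 5-(methoxymethoxy)-8,8-dimethyl-2-(methylsulfanyl)-9,10-dihydro-4H,8H-pyrano[2,3-f]chromen-4-one | CSc1cc(=O)c2c(OCOC)cc3OC(C)(C)CCc3c2o1 | intermediate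
6 | catechol | Oc1ccccc1O | starting material
7 | 3-chloro-3-methylbut-1-yne | CC(C)(Cl)C#C | starting material
8 | 2-[(2-methylbut-3-yn-2-yl)oxy]phenol | CC(C)(C#C)Oc1ccccc1O | intermediate
9 | 2,2-dimethyl-2H-chromen-8-ol | CC1(C)C=Cc2cccc(O)c2O1 | intermediate
10 | 2,2-dimethyl-2H-chromene-5,8-dione | CC1(C)C=CC2=C(O1)C(=O)C=CC2=O | intermediate (in situ)
11 | 5-O-methoxymethyl Formosanatin D | CC1(C)C=Cc2c(c(O)cc3c2oc2oc4c5c(cc(OCOC)c4c(=O)c23)OC(C)(C)CC5)O1 | intermediate (in situ)
12 | Formosanatin D | CC1(C)C=Cc2c(c(O)cc3c2oc2oc4c5c(cc(O)c4c(=O)c23)OC(C)(C)CC5)O1 | target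

**Totals**

Total steps: 6. Longest linear sequence: 4 (Steps 1, 2, 3, 6).

**Steps most likely to fail, with fallbacks**

1. Step 6. Risks: C3 of 5 may be too weak a nucleophile; the A-ring C6–H may compete; the quinone may be attacked at C7; the one-pot oxidation may be low-yielding. Fallback: isolate 10 (Fremy's salt oxidation of 9) and react it under BF3·OEt2 with the open-chain ketene dithioacetal of 4, 1-aryl-3,3-bis(methylthio)prop-2-en-1-one, which is the precedented furan-forming partner. The pyranone is then closed last by base-mediated displacement of the benzofuran C2–SMe by the single free A-ring phenol, before MOM removal (ring order inverted: furan first, pyranone second).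

2. Step 1. Risks: 6-acetyl versus 8-acetyl chroman selectivity and over-annulation. Fallback: make the pyran by a route that engages only the non-chelated para-OH, namely Knoevenagel/oxa-6π chromenylation of 1 with 3-methylbut-2-enal (EDDA) to 6-acetyl-5,7-dihydroxy-2,2-dimethyl-2H-chromene, then hydrogenation (H2, Pd/C) to 3.

3. Step 2. Risk: incomplete 7-OH versus 5-OH discrimination. Fallback: start from 2′,4′-dihydroxy-6′-methoxyacetophenone, in which the oxygen destined to be the chromone 5-OH is already differentiated. Carry the methyl ether through chroman annulation, CS2/MeI and the union, and unveil the peri-OH at the end by chelation-controlled demethylation with BCl3.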